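## Retrosynthetic overview

1. Ring C (the pyranone) is made last. The (2S)-flavanone is opened at O1–C2 to the open-chain 2′,6′-dihydroxychalcone; in the forward direction a chalcone-isomerase-type 6-endo oxa-Michael closure, run with a chiral bifunctional catalyst on the unprotected chalcone, forms the ring and the only stereocentre in one operation.
2. The chalcone Cα=Cβ bond comes from a protecting-group-free aldol condensation of the diprenylated acetophenone with vanillin.
3. The two aryl–prenyl bonds come from a prenyltransferase-like double C-prenylation of 2′,6′-dihydroxy-4′-methoxyacetophenone with prenyl bromide.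
4. Rings A and B are bought as arenes. Ring A of the chalcone is symmetric, so either ortho-hydroxyl closes to the same flavanone.

Assumption 1: 2′,6′-dihydroxy-4′-methoxyacetophenone is bought as a catalogue chemical.
Assumption 2: one pseudoenantiomer of the cinchona thiourea is taken to give the 2S series; which one has to be established for this substrate. The first run is checked by ECD (2S flavanones: positive Cotton effect near 330 nm, negative near 290 nm), and the pseudoenantiomer is chosen accordingly.

## Route

Step 1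
Reactants: 1 1-(2,6-dihydroxy-4-methoxyphenyl)ethan-1-one (2′,6′-dihydroxy-4′-methoxyacetophenone); 2 1-bromo-3-methylbut-2-ene (prenyl bromide)
Product: 4 1-[2,6-dihydroxy-4-methoxy-3,5-bis(3-methylbut-2-en-1-yl)phenyl]ethan-1-one, via mono-prenyl acetophenone 3 (not isolated)
Conditions: 2 (2.4 equiv), 10% aq KOH, 0 °C → rt, 3 h
Reagents that add atoms: none
Why: Phenoxide C-alkylation (C-prenylation of an ambident phenoxide): in water the phenoxide oxygens are solvated, so the soft allylic bromide attacks the only free ring carbons C3 and C5 (each ortho and para to an O⁻), the chemical counterpart of aromatic prenyltransferase chemistry, and no stereocentre is formed.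

Step 2
Reactants: 4 1-[2,6-dihydroxy-4-methoxy-3,5-bis(3-methylbut-2-en-1-yl)phenyl]ethan-1-one; 5 4-hydroxy-3-methoxybenzaldehyde (vanillin)
Product: 7 (2E)-1-[2,6-dihydroxy-4-methoxy-3,5-bis(3-methylbut-2-en-1-yl)phenyl]-3-(4-hydroxy-3-methoxyphenyl)prop-2-en-1-one, via β-hydroxyketone aldol adduct 6 (not isolated)
Conditions: LiHMDS (6.5 equiv), THF, −78 °C → rt, 16 h; then cold 1 M HCl to pH 4, 0 °C
Reagents that add atoms: none
Why: Claisen–Schmidt aldol condensation through the lithium polyanion: excess LiHMDS turns 4 into its diphenoxide-enolate, which adds to lithium vanillinate; the p-oxidobenzylic aldolate 6 loses hydroxide by an E1cB/quinone-methide pathway to the thermodynamic (E)-enone, which stays ring-open as its phenoxide until the cold, mildly acidic quench that the prenyl groups tolerate; no stereocentre is formed.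

Step 3
Reactants: 7 (2E)-1-[2,6-dihydroxy-4-methoxy-3,5-bis(3-methylbut-2-en-1-yl)phenyl]-3-(4-hydroxy-3-methoxyphenyl)prop-2-en-1-one
Product: 8 (2S)-5-hydroxy-2-(4-hydroxy-3-methoxyphenyl)-7-methoxy-6,8-bis(3-methylbut-2-en-1-yl)-2,3-dihydro-4H-chromen-4-one
Conditions: N-[3,5-bis(trifluoromethyl)phenyl]-N′-(6′-methoxycinchonan-9-yl)thiourea (10 mol%; 9-epi, quinidine- or quinine-derived, the pseudoenantiomer chosen for the 2S product), PhMe/CH2Cl2 4:1, 4 Å MS, −20 °C, 48 h; cold filtration through silica
Reagents that add atoms: none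
Why: Proposed new method: a small-molecule chalcone-isomerase mimic applied to an unactivated, fully unprotected chalcone — the quinuclidine nitrogen acts as general base on one ortho-OH while the other ortho-OH keeps the carbonyl hydrogen-bonded, planar and more electrophilic (ring A is symmetric, so both hydroxyls give the same product), and the thiourea N–H pair binds the enone oxygen and then the enolate, so the phenoxide adds to one face of Cβ inside a chiral ion pair (6-endo-trig oxa-Michael) and C2 is set as S under catalyst control before the enolate is protonated; the closest known reaction type is the cinchona-thiourea-catalysed enantioselective intramolecular oxa-Michael cyclisation of 2′-hydroxychalcones and of their α-ester-activated analogues to flavanones.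

## Compound list

1 | 1-(2,6-dihydroxy-4-methoxyphenyl)ethan-1-one (2′,6′-dihydroxy-4′-methoxyacetophenone) | CC(=O)c1c(O)cc(OC)cc1O | starting material
2 | 1-bromo-3-methylbut-2-ene (prenyl bromide) | CC(C)=CCBr | starting material
3 | 1-[2,6-dihydroxy-4-methoxy-3-(3-methylbut-2-en-1-yl)phenyl]ethan-1-one (mono-prenyl acetophenone, formed in the flask) | CC(=O)c1c(O)cc(OC)c(CC=C(C)C)c1O | intermediate
4 | 1-[2,6-dihydroxy-4-methoxy-3,5-bis(3-methylbut-2-en-1-yl)phenyl]ethan-1-one | CC(=O)c1c(O)c(CC=C(C)C)c(OC)c(CC=C(C)C)c1O | intermediate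
5 | 4-hydroxy-3-methoxybenzaldehyde (vanillin) | COc1cc(C=O)ccc1O | starting material
6 | 1-[2,6-dihydroxy-4-methoxy-3,5-bis(3-methylbut-2-en-1-yl)phenyl]-3-hydroxy-3-(4-hydroxy-3-methoxyphenyl)propan-1-one (racemic aldol adduct, formed in the flask) | COc1cc(C(O)CC(=O)c2c(O)c(CC=C(C)C)c(OC)c(CC=C(C)C)c2O)ccc1O | intermediate
7 | (2E)-1-[2,6-dihydroxy-4-methoxy-3,5-bis(3-methylbut-2-en-1-yl)phenyl]-3-(4-hydroxy-3-methoxyphenyl)prop-2-en-1-one | COc1cc(/C=C/C(=O)c2c(O)c(CC=C(C)C)c(OC)c(CC=C(C)C)c2O)ccc1O | intermediate
8 | (2S)-5-hydroxy-2-(4-hydroxy-3-methoxyphenyl)-7-methoxy-6,8-bis(3-methylbut-2-en-1-yl)-2,3-dihydro-4H-chromen-4-one | COc1cc([C@@H]2CC(=O)c3c(O)c(CC=C(C)C)c(OC)c(CC=C(C)C)c3O2)ccc1O | target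

## Summary

Total step count: 3
Longest linear sequence: 3 steps (1 → 4 → 7 → 8)

## Steps most likely to fail and fallbacks

Step 3 is the most uncertain. The unprotected chalcone can close without the catalyst to give racemate, the acidic 4-hydroxyl can tie up the amine as a salt, and the 4′-hydroxy-5-hydroxyflavanone can lose ee by retro-Michael opening. The fallback replaces asymmetric catalysis by resolution with recycling and sets out from 7. Warming 7 with NaOAc in EtOH at 60 °C gives the racemic flavanone 5-hydroxy-2-(4-hydroxy-3-methoxyphenyl)-7-methoxy-6,8-bis(3-methylbut-2-en-1-yl)-2,3-dihydro-4H-chromen-4-one F6. Preparative chiral SFC on an amylose tris(3,5-dimethylphenylcarbamate) phase separates it into 8 and the (2R)-enantiomer F7. F7 is reopened to 7 with aq KOH/EtOH followed by cold acidification and is cycled again. The fallback comes back to the route at 8.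

Step 2 may stall because lithium vanillinate is a weak electrophile and the ketone is flanked by two ortho substituents. The chalcone may also close to racemic flavanone during work-up; that material can be reopened with cold aq KOH. The fallback uses protecting groups and sets out from 4 and 5. Treating 4 with NaH and MOMCl in DMF at 0 °C gives 1-[4-methoxy-2,6-bis(methoxymethoxy)-3,5-bis(3-methylbut-2-en-1-yl)phenyl]ethan-1-one F3. Treating 5 with MOMCl and iPr2NEt in CH2Cl2 gives 3-methoxy-4-(methoxymethoxy)benzaldehyde F4. Condensation of the two with KOH in EtOH/H2O at rt gives the tris-MOM chalcone (2E)-3-[3-methoxy-4-(methoxymethoxy)phenyl]-1-[4-methoxy-2,6-bis(methoxymethoxy)-3,5-bis(3-methylbut-2-en-1-yl)phenyl]prop-2-en-1-one F5. Removing the three MOM groups with 3 M HCl in MeOH at rt returns to the route at 7.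

Step 1 can give O-prenyl ethers, geminal 3,3-diprenyl dienones and mono-prenyl material 3, so the yield of 4 may be low. The fallback installs the side chains by sigmatropic rearrangement and metathesis and sets out from 1. Allyl bromide with K2CO3 in DMF at 60 °C gives the bis-allyl ether 1-[4-methoxy-2,6-bis(prop-2-en-1-yloxy)phenyl]ethan-1-one F1. A double aromatic Claisen rearrangement in N,N-diethylaniline at 195 °C moves each allyl group to its only free ortho carbon and gives 1-[2,6-dihydroxy-4-methoxy-3,5-di(prop-2-en-1-yl)phenyl]ethan-1-one F2. Cross-metathesis with excess 2-methylbut-2-ene (Grubbs II, 5 mol%, CH2Cl2, 40 °C) turns both allyl groups into prenyl groups and returns to the route at 4.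

## Further compounds

F1 | step 1 | 1-[4-methoxy-2,6-bis(prop-2-en-1-yloxy)phenyl]ethan-1-one | CC(=O)c1c(OCC=C)cc(OC)cc1OCC=C
F2 | step 1 | 1-[2,6-dihydroxy-4-methoxy-3,5-di(prop-2-en-1-yl)phenyl]ethan-1-one | CC(=O)c1c(O)c(CC=C)c(OC)c(CC=C)c1O
F3 | step 2 | 1-[4-methoxy-2,6-bis(methoxymethoxy)-3,5-bis(3-methylbut-2-en-1-yl)phenyl]ethan-1-one | CC(=O)c1c(OCOC)c(CC=C(C)C)c(OC)c(CC=C(C)C)c1OCOC
F4 | step 2 | 3-methoxy-4-(methoxymethoxy)benzaldehyde | COCOc1ccc(C=O)cc1OC
F5 | step 2 | (2E)-3-[3-methoxy-4-(methoxymethoxy)phenyl]-1-[4-methoxy-2,6-bis(methoxymethoxy)-3,5-bis(3-methylbut-2-en-1-yl)phenyl]prop-2-en-1-one | COCOc1ccc(/C=C/C(=O)c2c(OCOC)c(CC=C(C)C)c(OC)c(CC=C(C)C)c2OCOC)cc1OC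
F6 | step 3 | racemic 5-hydroxy-2-(4-hydroxy-3-methoxyphenyl)-7-methoxy-6,8-bis(3-methylbut-2-en-1-yl)-2,3-dihydro-4H-chromen-4-one | COc1cc(C2CC(=O)c3c(O)c(CC=C(C)C)c(OC)c(CC=C(C)C)c3O2)ccc1O
F7 | step 3 | (2R)-5-hydroxy-2-(4-hydroxy-3-methoxyphenyl)-7-methoxy-6,8-bis(3-methylbut-2-en-1-yl)-2,3-dihydro-4H-chromen-4-one | COc1cc([C@H]2CC(=O)c3c(O)c(CC=C(C)C)c(OC)c(CC=C(C)C)c3O2)ccc1O
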